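Everything rests on reading ring C of the upper epiafzelechin unit as a 3-arylindan-1-one that lacks one atom, O1, which sits between C8a of ring A and C2. C8a is meta to O5 and O7 and is out of reach of electrophilic oxygenation. A Baeyer–Villiger shift of the aryl–carbonyl bond puts oxygen on that very carbon. In one operation the oxidation forms C8a–O1 and enlarges the five-membered ketone to the ring C lactone, leaving C4 untouched. Its precursor is the (3R)-4,6-dibenzyloxy-3-(protected epicatechin-8-yl)indan-1-one from an asymmetric reductive Heck closure, with C6' of ring D capped by bromine. C3 and C2 are then relayed from C4.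

Key step: step 9

Conventions:
- Flavan numbering is used. Unprimed atoms and rings A, B, C belong to the upper unit; primed atoms and rings D, E, F belong to the lower unit.
- Indanone C1, C2, C3 and C7a become flavan C2, C3, C4 and C8a.
- Bn = benzyl; TBS = tert-butyldimethylsilyl.
- EC = (2R,3R)-5,7-dibenzyloxy-2-(3,4-dibenzyloxyphenyl)-3-(TBS-oxy)chroman-8-yl; BrEC = its 6-bromo derivative.
- Compounds 1, 7, 19 and 25 are catalogue compounds.

Assumption: the sense of induction of the bisphosphine in step 7 is taken by analogy with simple 2'-halochalcones; if the (R)-ligand proves mismatched with the lower unit, its antipode is used and nothing else changes.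

Step 1
Reactants: 1 (−)-epicatechin
Product: 2 (2R,3R)-5,7-dibenzyloxy-2-(3,4-dibenzyloxyphenyl)chroman-3-ol
Conditions: BnBr (4.4 equiv), K2CO3, DMF, 0 °C → rt, argon
Reagents that add atoms: benzyl bromide, BrCc1ccccc1
Why: Williamson etherification in which K2CO3 ionises only the four phenols and not the secondary C3 alcohol, while the mild temperature should avoid base-induced C2 epimerisation, so no stereocentre is touched.

Step 2
Reactants: 2 (2R,3R)-5,7-dibenzyloxy-2-(3,4-dibenzyloxyphenyl)chroman-3-ol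
Product: 3 (2R,3R)-8-bromo-5,7-dibenzyloxy-2-(3,4-dibenzyloxyphenyl)chroman-3-ol
Conditions: NBS (1.0 equiv), CH2Cl2, −78 °C → rt
Reagents that add atoms: N-bromosuccinimide, O=C1CCC(=O)N1Br
Why: Electrophilic aromatic bromination, for which C8 of the phloroglucinol-type ring is the established kinetic site in perbenzylated flavan-3-ols and the catechol ring is much less activated.

Step 3
Reactants: 3 (2R,3R)-8-bromo-5,7-dibenzyloxy-2-(3,4-dibenzyloxyphenyl)chroman-3-ol
Product: 4 (2R,3R)-8-bromo-5,7-dibenzyloxy-2-(3,4-dibenzyloxyphenyl)-3-(TBS-oxy)chroman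
Conditions: TBSCl, imidazole, DMF, rt
Reagents that add atoms: tert-butyldimethylsilyl chloride, CC(C)(C)[Si](C)(C)Cl
Why: Standard imidazole-promoted silylation of the secondary alcohol, giving a group that should survive organolithium, hydroxide, palladium, peracid and hydride reagents and later leave with fluoride.

Step 4
Reactants: 4 (2R,3R)-8-bromo-5,7-dibenzyloxy-2-(3,4-dibenzyloxyphenyl)-3-(TBS-oxy)chroman
Product: 6 (2R,3R)-5,7-dibenzyloxy-2-(3,4-dibenzyloxyphenyl)-3-(TBS-oxy)chroman-8-carbaldehyde, via aryllithium 5 (not isolated)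
Conditions: n-BuLi, THF, −78 °C; DMF, −78 → 0 °C; H2O
Reagents that add atoms: N,N-dimethylformamide, CN(C)C=O
Why: Bromine–lithium exchange outruns benzylic deprotonation at −78 °C, and formylation of aryllithium 5 with DMF (Bouveault-type) places the carbon substituent at C8 without regiochemical doubt.

Step 5
Reactants: 7 3,5-dibenzyloxyacetophenone
Product: 8 1-(2-bromo-3,5-dibenzyloxyphenyl)ethanone
Conditions: NBS (1.0 equiv), MeCN, 0 °C → rt
Reagents that add atoms: N-bromosuccinimide, O=C1CCC(=O)N1Br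
Why: Electrophilic aromatic bromination in a polar solvent should go to C2, which is para to one ether and ortho to the other, because C4 between the two ethers is more crowded and side-chain bromination needs acid or radical conditions.

Step 6
Reactants: 6 (2R,3R)-5,7-dibenzyloxy-2-(3,4-dibenzyloxyphenyl)-3-(TBS-oxy)chroman-8-carbaldehyde; 8 1-(2-bromo-3,5-dibenzyloxyphenyl)ethanone
Product: 10 (E)-1-(2-bromo-3,5-dibenzyloxyphenyl)-3-(EC)prop-2-en-1-one, via aldol adduct 9 (not isolated)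
Conditions: KOH, EtOH–THF, rt
Reagents that add atoms: none
Why: Claisen–Schmidt condensation in which the aldehyde cannot enolise, the methyl ketone is the only enolate source, and E1cB loss of water from aldol 9 gives the conjugated E-enone under thermodynamic control.

Step 7
Reactants: 10 (E)-1-(2-bromo-3,5-dibenzyloxyphenyl)-3-(EC)prop-2-en-1-one
Product: 11 (3R)-4,6-dibenzyloxy-3-(EC)indan-1-one
Conditions: Pd(OAc)2 (10 mol %), (R)-3,5-Xyl-MeO-BIPHEP (12 mol %), HCO2Na, DMF–ethylene glycol, 80 °C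
Reagents that add atoms: none
Why: Asymmetric intramolecular reductive Heck reaction of a 2'-halochalcone, in which oxidative addition at the acyl-activated C–Br bond, carbopalladation joining that aryl carbon to the enone β-carbon and hydride transfer from formate close the five-membered ring; the chiral bisphosphine (bromide dissociation helped by the glycol) selects the alkene face and so sets C3 as R (the future C4), and any minor epimer is a diastereomer removable by chromatography.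

Step 8
Reactants: 11 (3R)-4,6-dibenzyloxy-3-(EC)indan-1-one
Product: 12 (3R)-4,6-dibenzyloxy-3-(BrEC)indan-1-one
Conditions: NBS (1.0 equiv), CH2Cl2, −78 → 0 °C
Reagents that add atoms: N-bromosuccinimide, O=C1CCC(=O)N1Br
Why: Electrophilic aromatic bromination at C6', the only free position of the trioxygenated ring D and far more nucleophilic than the acyl-deactivated indanone ring or ring E, installs a cap that makes ring D poorer in electrons, removes its last C–H and leaves in the final hydrogenolysis at no cost in steps.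

Step 9
Reactants: 12 (3R)-4,6-dibenzyloxy-3-(BrEC)indan-1-one
Product: 14 (4R)-5,7-dibenzyloxy-4-(BrEC)chroman-2-one, via Criegee adduct 13 (not isolated)
Conditions: m-CPBA (3 equiv), NaHCO3, CH2Cl2, 0 °C → rt, dark
Reagents that add atoms: m-chloroperbenzoic acid, O=C(OO)c1cccc(Cl)c1
Why: The peracid adds to the C1 carbonyl to give Criegee adduct 13, in which aryl carbon C7a (the future C8a), placed anti to the O–O bond, shifts from carbon to oxygen as 3-chlorobenzoate departs. This is the Baeyer–Villiger oxidation of 1-indanones to 3,4-dihydrocoumarins, which is also known for 3-aryl-1-indanones. Ring C is not closed by a cyclisation but arises by a one-atom ring expansion (1,2-shift) of the five-membered ketone, with C8a–O1 as the only new bond. No stereocentre is made, and C4 lies β to the carbonyl and outside the migrating bond, so its R configuration should be carried over. The first selectivity needed is aryl over CH2 migration, which rests on the higher migratory aptitude of an aryl carbon that can bridge through its π system compared with a primary alkyl carbon, and on both ring A ethers being meta to the carbonyl so that they do not slow peracid addition. The second is ketone over arene oxidation, which rests on the C6' bromine (ring D has no C–H left and is less electron rich), on the acyl group that deactivates ring A, and on the NaHCO3 buffer that suppresses acid-promoted arene hydroxylation and silyl loss.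

Step 10
Reactants: 14 (4R)-5,7-dibenzyloxy-4-(BrEC)chroman-2-one
Product: 16 (4R)-2-acetoxy-5,7-dibenzyloxy-4-(BrEC)chroman (both C2 epimers), via diisobutylaluminium hemiacetal 15 (not isolated)
Conditions: i-Bu2AlH (1.1 equiv), CH2Cl2, −78 °C; then pyridine, DMAP, Ac2O, −78 → 0 °C
Reagents that add atoms: acetic anhydride, CC(=O)OC(C)=O
Why: Reductive acetylation of a lactone, in which the aluminium hemiacetal 15 is stable at −78 °C and is acylated in its closed form, avoiding over-reduction and the ring–chain equilibrium of the free lactol; the C2 configuration is of no consequence here.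

Step 11
Reactants: 16 (4R)-2-acetoxy-5,7-dibenzyloxy-4-(BrEC)chroman
Product: 18 (4R)-5,7-dibenzyloxy-4-(BrEC)-4H-chromene, via oxocarbenium triflate 17 (not isolated)
Conditions: TMSOTf, i-Pr2NEt, CH2Cl2, −20 °C → rt
Reagents that add atoms: none
Why: Silyl triflate–amine elimination of an acetal-type acetate, in which TMSOTf ionises the anomeric acetate to ion 17 and the hindered amine removes a proton from C3, the only β-position, to give the cyclic enol ether without touching C4.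

Step 12
Reactants: 18 (4R)-5,7-dibenzyloxy-4-(BrEC)-4H-chromene; 19 4-benzyloxybromobenzene
Product: 23 (2R,3R,4R)-5,7-dibenzyloxy-2-(4-benzyloxyphenyl)-4-(BrEC)chroman-3-ol, via 4-benzyloxyphenyllithium 20 (not isolated), via bis(4-benzyloxyphenyl)zinc 21 (not isolated), via 2,3-epoxychroman 22 (not isolated)
Conditions: dimethyldioxirane (acetone solution), CH2Cl2, −40 → 0 °C, volatiles removed; then 21 (from 19: n-BuLi, THF, −78 °C; ZnBr2; solvent changed to toluene–n-Bu2O), 0 °C → rt; H2O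
Reagents that add atoms: dimethyldioxirane, CC1(C)OO1
Why: Dimethyldioxirane epoxidation of a cyclic enol ether followed by syn opening of the acetal epoxide with a diarylzinc in a non-coordinating solvent, as practised on glycal epoxides; the C4 aryl group, held pseudoaxial by the peri C5 ether, shields the β face so that oxygen enters on the α face and sets C3 trans to C4, after which zinc binds the epoxide oxygen and hands its aryl group to C2 on the same α face, setting C2 cis to O3 and trans to C4.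

Step 13
Reactants: 23 (2R,3R,4R)-5,7-dibenzyloxy-2-(4-benzyloxyphenyl)-4-(BrEC)chroman-3-ol
Product: 24 (2R,3R,4R)-5,7-dibenzyloxy-2-(4-benzyloxyphenyl)-4-[(2R,3R)-6-bromo-5,7-dibenzyloxy-2-(3,4-dibenzyloxyphenyl)-3-hydroxychroman-8-yl]chroman-3-ol
Conditions: HF·pyridine, pyridine–THF, 0 °C → rt
Reagents that add atoms: none
Why: Fluoride-driven cleavage of the remaining silyl ether under pyridine-buffered conditions that should leave the benzyl ethers, the aryl bromide and the C4–C8' bond alone.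

Step 14
Reactants: 24 the 3,3'-diol of step 13; 25 3,4,5-tribenzyloxybenzoic acid
Product: 26 3,3'-bis-O-(3,4,5-tribenzyloxybenzoyl) derivative of 24
Conditions: 25 (3 equiv), DCC, DMAP, CH2Cl2, rt
Reagents that add atoms: none
Why: Steglich esterification with DMAP as acyl-transfer catalyst acylates both axial secondary alcohols, and since only O–H bonds are broken the configuration at C3 and C3' is retained.

Step 15
Reactants: 26 3,3'-bis-O-(3,4,5-tribenzyloxybenzoyl) derivative of 24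
Product: 27 epiafzelechin 3-O-gallate-(4β→8)-epicatechin 3-O-gallate (CNP0291968.1)
Conditions: H2 (1 atm), Pd(OH)2/C, NaOAc, THF–MeOH–H2O, rt
Reagents that add atoms: none
Why: Catalytic hydrogenolysis cleaves the thirteen benzyl ethers and the C6'–Br bond in one operation, with NaOAc taking up the HBr so that the acid-labile C4–C8' bond and the gallate esters should survive; no stereocentre is involved.

Compound list
1 | (−)-epicatechin | O[C@@H]1Cc2c(O)cc(O)cc2O[C@@H]1c1ccc(O)c(O)c1 | starting material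
2 | (2R,3R)-5,7-dibenzyloxy-2-(3,4-dibenzyloxyphenyl)chroman-3-ol | O[C@@H]1Cc2c(OCc9ccccc9)cc(OCc9ccccc9)cc2O[C@@H]1c1ccc(OCc9ccccc9)c(OCc9ccccc9)c1 | intermediate
3 | (2R,3R)-8-bromo-5,7-dibenzyloxy-2-(3,4-dibenzyloxyphenyl)chroman-3-ol | O[C@@H]1Cc2c(OCc9ccccc9)cc(OCc9ccccc9)c(Br)c2O[C@@H]1c1ccc(OCc9ccccc9)c(OCc9ccccc9)c1 | intermediate
4 | (2R,3R)-8-bromo-5,7-dibenzyloxy-2-(3,4-dibenzyloxyphenyl)-3-(TBS-oxy)chroman | CC(C)(C)[Si](C)(C)O[C@@H]1Cc2c(OCc9ccccc9)cc(OCc9ccccc9)c(Br)c2O[C@@H]1c1ccc(OCc9ccccc9)c(OCc9ccccc9)c1 | intermediate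
5 | 8-lithio analogue of 4 (aryllithium) | CC(C)(C)[Si](C)(C)O[C@@H]1Cc2c(OCc9ccccc9)cc(OCc9ccccc9)c([Li])c2O[C@@H]1c1ccc(OCc9ccccc9)c(OCc9ccccc9)c1 | intermediate
6 | (2R,3R)-5,7-dibenzyloxy-2-(3,4-dibenzyloxyphenyl)-3-(TBS-oxy)chroman-8-carbaldehyde | CC(C)(C)[Si](C)(C)O[C@@H]1Cc2c(OCc9ccccc9)cc(OCc9ccccc9)c(C=O)c2O[C@@H]1c1ccc(OCc9ccccc9)c(OCc9ccccc9)c1 | intermediate
7 | 3,5-dibenzyloxyacetophenone | CC(=O)c1cc(OCc2ccccc2)cc(OCc2ccccc2)c1 | starting material
8 | 1-(2-bromo-3,5-dibenzyloxyphenyl)ethanone | CC(=O)c1cc(OCc9ccccc9)cc(OCc9ccccc9)c1Br | intermediate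
9 | aldol adduct, 1-(2-bromo-3,5-dibenzyloxyphenyl)-3-hydroxy-3-(EC)propan-1-one (carbinol epimers) | O=C(CC(O)c2c(OCc9ccccc9)cc(OCc9ccccc9)c3c2O[C@H](c2ccc(OCc9ccccc9)c(OCc9ccccc9)c2)[C@H](O[Si](C)(C)C(C)(C)C)C3)c1cc(OCc9ccccc9)cc(OCc9ccccc9)c1Br | intermediate
10 | (E)-1-(2-bromo-3,5-dibenzyloxyphenyl)-3-(EC)prop-2-en-1-one | O=C(/C=C/c2c(OCc9ccccc9)cc(OCc9ccccc9)c3c2O[C@H](c2ccc(OCc9ccccc9)c(OCc9ccccc9)c2)[C@H](O[Si](C)(C)C(C)(C)C)C3)c1cc(OCc9ccccc9)cc(OCc9ccccc9)c1Br | intermediate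
11 | (3R)-4,6-dibenzyloxy-3-(EC)indan-1-one | O=C1C[C@@H](c2c(OCc9ccccc9)cc(OCc9ccccc9)c3c2O[C@H](c2ccc(OCc9ccccc9)c(OCc9ccccc9)c2)[C@H](O[Si](C)(C)C(C)(C)C)C3)c2c(OCc9ccccc9)cc(OCc9ccccc9)cc21 | intermediate
12 | (3R)-4,6-dibenzyloxy-3-(BrEC)indan-1-one | O=C1C[C@@H](c2c(OCc9ccccc9)c(Br)c(OCc9ccccc9)c3c2O[C@H](c2ccc(OCc9ccccc9)c(OCc9ccccc9)c2)[C@H](O[Si](C)(C)C(C)(C)C)C3)c2c(OCc9ccccc9)cc(OCc9ccccc9)cc21 | intermediate
13 | Criegee adduct, 1-hydroxy-1-(3-chlorobenzoylperoxy)indane derived from 12 (C1 epimers) | OC1(OOC(=O)c4cccc(Cl)c4)C[C@@H](c2c(OCc9ccccc9)c(Br)c(OCc9ccccc9)c3c2O[C@H](c2ccc(OCc9ccccc9)c(OCc9ccccc9)c2)[C@H](O[Si](C)(C)C(C)(C)C)C3)c2c(OCc9ccccc9)cc(OCc9ccccc9)cc21 | intermediate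
14 | (4R)-5,7-dibenzyloxy-4-(BrEC)chroman-2-one | O=C1C[C@@H](c2c(OCc9ccccc9)c(Br)c(OCc9ccccc9)c3c2O[C@H](c2ccc(OCc9ccccc9)c(OCc9ccccc9)c2)[C@H](O[Si](C)(C)C(C)(C)C)C3)c2c(OCc9ccccc9)cc(OCc9ccccc9)cc2O1 | intermediate
15 | diisobutylaluminium hemiacetal of 14 (C2 epimers) | CC(C)C[Al](CC(C)C)OC1C[C@@H](c2c(OCc9ccccc9)c(Br)c(OCc9ccccc9)c3c2O[C@H](c2ccc(OCc9ccccc9)c(OCc9ccccc9)c2)[C@H](O[Si](C)(C)C(C)(C)C)C3)c2c(OCc9ccccc9)cc(OCc9ccccc9)cc2O1 | intermediate
16 | (4R)-2-acetoxy-5,7-dibenzyloxy-4-(BrEC)chroman (C2 epimers) | CC(=O)OC1C[C@@H](c2c(OCc9ccccc9)c(Br)c(OCc9ccccc9)c3c2O[C@H](c2ccc(OCc9ccccc9)c(OCc9ccccc9)c2)[C@H](O[Si](C)(C)C(C)(C)C)C3)c2c(OCc9ccccc9)cc(OCc9ccccc9)cc2O1 | intermediate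
17 | (4S)-5,7-dibenzyloxy-4-(BrEC)-3,4-dihydrochromenylium triflate | C=1C[C@@H](c2c(OCc9ccccc9)c(Br)c(OCc9ccccc9)c3c2O[C@H](c2ccc(OCc9ccccc9)c(OCc9ccccc9)c2)[C@H](O[Si](C)(C)C(C)(C)C)C3)c2c(OCc9ccccc9)cc(OCc9ccccc9)cc2[O+]=1.[O-]S(=O)(=O)C(F)(F)F | intermediate
18 | (4R)-5,7-dibenzyloxy-4-(BrEC)-4H-chromene | C1=C[C@@H](c2c(OCc9ccccc9)c(Br)c(OCc9ccccc9)c3c2O[C@H](c2ccc(OCc9ccccc9)c(OCc9ccccc9)c2)[C@H](O[Si](C)(C)C(C)(C)C)C3)c2c(OCc9ccccc9)cc(OCc9ccccc9)cc2O1 | intermediate
19 | 4-benzyloxybromobenzene | Brc1ccc(OCc2ccccc2)cc1 | starting material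
20 | 4-benzyloxyphenyllithium | [Li]c1ccc(OCc2ccccc2)cc1 | intermediate
21 | bis(4-benzyloxyphenyl)zinc | c1ccccc1COc1ccc([Zn]c2ccc(OCc3ccccc3)cc2)cc1 | intermediate
22 | (2S,3R,4R)-5,7-dibenzyloxy-4-(BrEC)-2,3-epoxychroman (epoxide on the α face, trans to the C4 aryl group) | O4[C@@H]5[C@@H](c2c(OCc9ccccc9)c(Br)c(OCc9ccccc9)c3c2O[C@H](c2ccc(OCc9ccccc9)c(OCc9ccccc9)c2)[C@H](O[Si](C)(C)C(C)(C)C)C3)c2c(OCc9ccccc9)cc(OCc9ccccc9)cc2O[C@H]45 | intermediate
23 | (2R,3R,4R)-5,7-dibenzyloxy-2-(4-benzyloxyphenyl)-4-(BrEC)chroman-3-ol | O[C@@H]1[C@@H](c2c(OCc9ccccc9)c(Br)c(OCc9ccccc9)c3c2O[C@H](c2ccc(OCc9ccccc9)c(OCc9ccccc9)c2)[C@H](O[Si](C)(C)C(C)(C)C)C3)c2c(OCc9ccccc9)cc(OCc9ccccc9)cc2O[C@@H]1c1ccc(OCc9ccccc9)cc1 | intermediate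
24 | 3,3'-diol: (2R,3R,4R)-5,7-dibenzyloxy-2-(4-benzyloxyphenyl)-4-[(2R,3R)-6-bromo-5,7-dibenzyloxy-2-(3,4-dibenzyloxyphenyl)-3-hydroxychroman-8-yl]chroman-3-ol | O[C@@H]1[C@@H](c2c(OCc9ccccc9)c(Br)c(OCc9ccccc9)c3c2O[C@H](c2ccc(OCc9ccccc9)c(OCc9ccccc9)c2)[C@H](O)C3)c2c(OCc9ccccc9)cc(OCc9ccccc9)cc2O[C@@H]1c1ccc(OCc9ccccc9)cc1 | intermediate
25 | 3,4,5-tribenzyloxybenzoic acid | O=C(O)c1cc(OCc9ccccc9)c(OCc9ccccc9)c(OCc9ccccc9)c1 | starting material
26 | 3,3'-bis-O-(3,4,5-tribenzyloxybenzoyl) derivative of 24 | O=C(O[C@@H]1[C@@H](c2c(OCc9ccccc9)c(Br)c(OCc9ccccc9)c3c2O[C@H](c2ccc(OCc9ccccc9)c(OCc9ccccc9)c2)[C@H](OC(=O)c2cc(OCc9ccccc9)c(OCc9ccccc9)c(OCc9ccccc9)c2)C3)c2c(OCc9ccccc9)cc(OCc9ccccc9)cc2O[C@@H]1c1ccc(OCc9ccccc9)cc1)c1cc(OCc9ccccc9)c(OCc9ccccc9)c(OCc9ccccc9)c1 | intermediate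
27 | epiafzelechin 3-O-gallate-(4β→8)-epicatechin 3-O-gallate, (2R,3R,4R) upper unit and (2'R,3'R) lower unit | O=C(O[C@@H]1[C@@H](c2c(O)cc(O)c3c2O[C@H](c2ccc(O)c(O)c2)[C@H](OC(=O)c2cc(O)c(O)c(O)c2)C3)c2c(O)cc(O)cc2O[C@@H]1c1ccc(O)cc1)c1cc(O)c(O)c(O)c1 | target

Total step count: 15. Longest linear sequence: 14 steps (steps 1–4 and 6–15).

Steps most likely to fail

Step 9.
- What may go wrong: oxygen insertion may be slow, because the migrating carbon gains nothing from the two meta ethers. Methylene migration, or slow oxidation of rings A and E or of the product, could then take over.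
- Fallback: give up the ring expansion and build the lactone by annulation, setting out from aldehyde 6.
- Knoevenagel condensation of 6 with 2,2-dimethyl-1,3-dioxane-4,6-dione (pyrrolidine/AcOH cat., toluene) should give the arylidene dioxanedione F1.
- Yb(OTf)3-catalysed reaction of F1 with commercial 3,5-dibenzyloxyphenol goes by C-alkylation ortho to the OH, then acyl transfer with loss of acetone and CO2. It should give the debromo lactone F2 as two C4 epimers, which are diastereomers and are separated.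
- NBS then caps C6', and the route is rejoined at 14.

Step 12.
- What may go wrong: the labile acetal epoxide may rearrange before aryl transfer, or the aryl group may be delivered from a loosened ion pair with poor facial fidelity.
- Fallback: reverse the order of bond formation at C2 (aryl first, hydride last), setting out from lactone 14.
- KN(SiMe3)2 followed by 2-(phenylsulfonyl)-3-phenyloxaziridine at −78 °C should hydroxylate the enolate anti to the C4 aryl group to give the 3,4-trans hydroxylactone F3.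
- TBSOTf/2,6-lutidine gives the silyl ether F4.
- 4-Benzyloxyphenylmagnesium bromide (from 19 and Mg) adds once to give the hemiketal F5.
- Et3SiH/BF3·OEt2 at −78 °C should reduce the derived 2-aryl oxocarbenium ion from the face anti to the pseudoaxial C3 silyl ether, as in lactol reductions to C-aryl glycosides, to give the bis-silyl ether F6.
- HF·pyridine removes both silyl groups, and the route is rejoined at 24.

Step 7.
- What may go wrong: formate may reduce the arylpalladium bromide before the slow insertion into the crowded enone (hydrodebromination), facial control may be weak, and benzyl ethers may be lost if palladium metal separates.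
- Fallback: close the same bond without a hydride source, setting out from chalcone 10.
- Miyaura borylation (Pd(dppf)Cl2, B2pin2, KOAc, dioxane) should give the boronate F7.
- Rhodium-catalysed asymmetric intramolecular 1,4-addition ([Rh(C2H4)2Cl]2, MonoPhos, aq K3PO4, toluene) then returns to 11.

Further compounds
F1 | step 9 | 5-[(EC)methylidene]-2,2-dimethyl-1,3-dioxane-4,6-dione | CC1(C)OC(=O)C(=Cc2c(OCc9ccccc9)cc(OCc9ccccc9)c3c2O[C@H](c2ccc(OCc9ccccc9)c(OCc9ccccc9)c2)[C@H](O[Si](C)(C)C(C)(C)C)C3)C(=O)O1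
F2 | step 9 | (4R)-5,7-dibenzyloxy-4-(EC)chroman-2-one | O=C1C[C@@H](c2c(OCc9ccccc9)cc(OCc9ccccc9)c3c2O[C@H](c2ccc(OCc9ccccc9)c(OCc9ccccc9)c2)[C@H](O[Si](C)(C)C(C)(C)C)C3)c2c(OCc9ccccc9)cc(OCc9ccccc9)cc2O1
F3 | step 12 | (3R,4R)-5,7-dibenzyloxy-3-hydroxy-4-(BrEC)chroman-2-one | O[C@@H]1[C@@H](c2c(OCc9ccccc9)c(Br)c(OCc9ccccc9)c3c2O[C@H](c2ccc(OCc9ccccc9)c(OCc9ccccc9)c2)[C@H](O[Si](C)(C)C(C)(C)C)C3)c2c(OCc9ccccc9)cc(OCc9ccccc9)cc2OC1=O
F4 | step 12 | (3R,4R)-5,7-dibenzyloxy-3-(TBS-oxy)-4-(BrEC)chroman-2-one | CC(C)(C)[Si](C)(C)O[C@@H]1[C@@H](c2c(OCc9ccccc9)c(Br)c(OCc9ccccc9)c3c2O[C@H](c2ccc(OCc9ccccc9)c(OCc9ccccc9)c2)[C@H](O[Si](C)(C)C(C)(C)C)C3)c2c(OCc9ccccc9)cc(OCc9ccccc9)cc2OC1=O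
F5 | step 12 | (3R,4R)-5,7-dibenzyloxy-2-(4-benzyloxyphenyl)-3-(TBS-oxy)-4-(BrEC)chroman-2-ol (C2 epimers) | CC(C)(C)[Si](C)(C)O[C@@H]1[C@@H](c2c(OCc9ccccc9)c(Br)c(OCc9ccccc9)c3c2O[C@H](c2ccc(OCc9ccccc9)c(OCc9ccccc9)c2)[C@H](O[Si](C)(C)C(C)(C)C)C3)c2c(OCc9ccccc9)cc(OCc9ccccc9)cc2OC1(O)c1ccc(OCc9ccccc9)cc1
F6 | step 12 | (2R,3R,4R)-5,7-dibenzyloxy-2-(4-benzyloxyphenyl)-3-(TBS-oxy)-4-(BrEC)chroman | CC(C)(C)[Si](C)(C)O[C@@H]1[C@@H](c2c(OCc9ccccc9)c(Br)c(OCc9ccccc9)c3c2O[C@H](c2ccc(OCc9ccccc9)c(OCc9ccccc9)c2)[C@H](O[Si](C)(C)C(C)(C)C)C3)c2c(OCc9ccccc9)cc(OCc9ccccc9)cc2O[C@@H]1c1ccc(OCc9ccccc9)cc1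
F7 | step 7 | (E)-1-[3,5-dibenzyloxy-2-(4,4,5,5-tetramethyl-1,3,2-dioxaborolan-2-yl)phenyl]-3-(EC)prop-2-en-1-one | O=C(/C=C/c2c(OCc9ccccc9)cc(OCc9ccccc9)c3c2O[C@H](c2ccc(OCc9ccccc9)c(OCc9ccccc9)c2)[C@H](O[Si](C)(C)C(C)(C)C)C3)c1cc(OCc9ccccc9)cc(OCc9ccccc9)c1B4OC(C)(C)C(C)(C)O4
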